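**Retrosynthetic overview**
1. The target is read as epiafzelechin-(4β→8)-epiafzelechin-(4β→8)-4′-O-methylepigallocatechin: every unit 2R,3R (2,3-cis), both interflavan bonds 4β and trans to the 3-OH (top C4 R, middle C4 S). It is released from its deca-O-benzyl ether by hydrogenolysis.
2. The two C4–C8 bonds go back to one 4β-alkoxy electrophile (made from the epiafzelechin monomer by oxidative C4–O bond formation), added first to the 4′-O-methylepigallocatechin monomer and then to the resulting dimer.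
3. Key disconnection in each flavan unit: the O1–C2 aryl ether C–O bond, formed with inversion between 3,5-bis(benzyloxy)phenol and an erythro epoxy alcohol; the epoxide oxygen is the future 3-OH.
4. Ring C of each unit is closed last, at C4–C4a, by epoxide–arene cyclisation onto the preformed rings A and B; the three C rings exist before the units are joined.
5. Each epoxy alcohol comes from an aryl aldehyde in one flask by asymmetric vinylation and tartrate-controlled epoxidation (C3–O bond).

Assumption: 3,5-bis(benzyloxy)phenol is bought as a catalogue phenol and Zn(CH=CH2)2 is used as a salt-free toluene stock solution made beforehand from CH2=CHMgBr and ZnCl2.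

**Route**

Step 1
Reactants: 1 4-(benzyloxy)benzaldehyde
Product: 3 (S)-[4-(benzyloxy)phenyl][(R)-oxiran-2-yl]methanol, via vinylzinc (R)-allylic alkoxide 2 (not isolated)
Conditions: Zn(CH=CH2)2 (1.5 equiv), (+)-MIB (5 mol %), toluene, −30 → 0 °C; then Ti(OiPr)4 (20 mol %), L-(+)-DIPT (24 mol %), TBHP (3 equiv), 4 Å MS, CH2Cl2, −20 °C
Reagents that add atoms: divinylzinc, C=C[Zn]C=C; tert-butyl hydroperoxide, CC(C)(C)OO
Why: Proposed new method: the (+)-MIB–zinc chelate transfers one vinyl group of Zn(CH=CH2)2 to a single face of the aldehyde to give the (R)-allylic zinc alkoxide, which exchanges onto titanium and is epoxidised by TBHP under L-(+)-tartrate control in the matched sense, oxygen being delivered anti to the aryl group to set the (R)-epoxide centre (erythro) while the small amount of (S)-alkoxide reacts far more slowly and is left behind; the closest known reaction types are the amino-alcohol-catalysed addition of alkenylzinc reagents to aldehydes with in situ Ti(OiPr)4/TBHP epoxidation of the zinc alkoxide and the Sharpless asymmetric epoxidation of secondary allylic alcohols, which have not been merged for a parent vinyl group under tartrate control.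

Step 2
Reactants: 3 (S)-[4-(benzyloxy)phenyl][(R)-oxiran-2-yl]methanol; 4 3,5-bis(benzyloxy)phenol
Product: 5 (R)-2-{(R)-[3,5-bis(benzyloxy)phenoxy][4-(benzyloxy)phenyl]methyl}oxirane
Conditions: 4 (1.2 equiv), PPh3, DIAD, toluene, 0 °C → rt
Reagents that add atoms: none
Why: Mitsunobu etherification, in which the phenol displaces the oxyphosphonium of the secondary carbinol by SN2 with inversion (cold, non-polar medium to suppress ionisation), so the erythro alcohol becomes the threo aryl ether carrying the future C2 (R) and C3 (R) centres while the epoxide survives the neutral conditions.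

Step 3
Reactants: 5 (R)-2-{(R)-[3,5-bis(benzyloxy)phenoxy][4-(benzyloxy)phenyl]methyl}oxirane
Product: 6 (2R,3R)-5,7-bis(benzyloxy)-2-[4-(benzyloxy)phenyl]chroman-3-ol (5,7,4′-tri-O-benzyl-epiafzelechin)
Conditions: AuCl3 (5 mol %), AgOTf (15 mol %), N,N′-diphenylthiourea (5 mol %), ClCH2CH2Cl, rt
Reagents that add atoms: none
Why: Intramolecular Friedel–Crafts epoxide–arene cycloalkylation, in which the gold Lewis acid activates the terminal epoxide and the trioxygenated ring attacks its CH2 carbon ortho to the ether oxygen in the 6-endo mode, closing ring C without touching either stereocentre so that the threo ether gives the 2,3-cis flavan-3-ol.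

Step 4
Reactants: 7 3,4,5-trihydroxybenzaldehyde
Product: 9 3,5-bis(benzyloxy)-4-methoxybenzaldehyde, via 3,5-dihydroxy-4-methoxybenzaldehyde 8 (not isolated)
Conditions: MeI (1.05 equiv), NaHCO3 (1.1 equiv), DMF, N2, 40 °C; then BnBr (2.4 equiv), K2CO3 (3 equiv), 60 °C
Reagents that add atoms: methyl iodide, CI; benzyl bromide, BrCc1ccccc1
Why: Two-stage Williamson ether synthesis, in which the 4-OH (para to the formyl group and flanked by two hydroxyls) is the only phenol ionised by the weak base and is methylated first, after which the stronger base benzylates the two remaining phenols; no stereocentre is formed.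

Step 5
Reactants: 9 3,5-bis(benzyloxy)-4-methoxybenzaldehyde
Product: 11 (S)-[3,5-bis(benzyloxy)-4-methoxyphenyl][(R)-oxiran-2-yl]methanol, via vinylzinc (R)-allylic alkoxide 10 (not isolated)
Conditions: Zn(CH=CH2)2 (1.5 equiv), (+)-MIB (5 mol %), toluene, −30 → 0 °C; then Ti(OiPr)4 (20 mol %), L-(+)-DIPT (24 mol %), TBHP (3 equiv), 4 Å MS, CH2Cl2, −20 °C
Reagents that add atoms: divinylzinc, C=C[Zn]C=C; tert-butyl hydroperoxide, CC(C)(C)OO
Why: Proposed new method: the same tandem as in step 1, the (+)-MIB–zinc chelate setting the (R)-alkoxide centre by face-selective vinyl transfer and the matched L-(+)-tartrate–titanium catalyst then delivering oxygen anti to the aryl group to set the (R)-epoxide centre (erythro); the closest known reaction types are amino-alcohol-catalysed alkenylzinc addition with in situ epoxidation of the zinc alkoxide and the Sharpless asymmetric epoxidation of secondary allylic alcohols.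

Step 6
Reactants: 11 (S)-[3,5-bis(benzyloxy)-4-methoxyphenyl][(R)-oxiran-2-yl]methanol; 4 3,5-bis(benzyloxy)phenol
Product: 12 (R)-2-{(R)-[3,5-bis(benzyloxy)-4-methoxyphenyl][3,5-bis(benzyloxy)phenoxy]methyl}oxirane
Conditions: 4 (1.2 equiv), PPh3, DIAD, toluene, 0 °C → rt
Reagents that add atoms: none
Why: Mitsunobu etherification with SN2 inversion at the carbinol, as in step 2, giving the threo aryl ether with the future C2 (R) and C3 (R) centres; the twisted 4-methoxy group is a weak donor, so ionisation is less of a threat than in step 2.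

Step 7
Reactants: 12 (R)-2-{(R)-[3,5-bis(benzyloxy)-4-methoxyphenyl][3,5-bis(benzyloxy)phenoxy]methyl}oxirane
Product: 13 (2R,3R)-5,7-bis(benzyloxy)-2-[3,5-bis(benzyloxy)-4-methoxyphenyl]chroman-3-ol (5,7,3′,5′-tetra-O-benzyl-4′-O-methyl-epigallocatechin)
Conditions: AuCl3 (5 mol %), AgOTf (15 mol %), N,N′-diphenylthiourea (5 mol %), ClCH2CH2Cl, rt
Reagents that add atoms: none
Why: Intramolecular Friedel–Crafts epoxide–arene cycloalkylation as in step 3, the more nucleophilic phloroglucinol-type ring closing the six-membered ring C at the epoxide CH2 with both stereocentres retained (2,3-cis).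

Step 8
Reactants: 6 (2R,3R)-5,7-bis(benzyloxy)-2-[4-(benzyloxy)phenyl]chroman-3-ol
Product: 14 (2R,3R,4S)-5,7-bis(benzyloxy)-2-[4-(benzyloxy)phenyl]-4-(2-ethoxyethoxy)chroman-3-ol (4β ether)
Conditions: DDQ (2 equiv), HOCH2CH2OEt (5 equiv), CH2Cl2, rt
Reagents that add atoms: 2-ethoxyethanol, CCOCCO
Why: DDQ benzylic C–H oxidation with alcohol trapping, in which hydride is taken from C4 (the cation is stabilised as a quinone methide by the 5,7-dioxygenated ring A) and the alcohol adds trans to the 3-OH to give the 4β (4S) ether, a C–O bond that later serves as the leaving group.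

Step 9
Reactants: 14 (2R,3R,4S)-5,7-bis(benzyloxy)-2-[4-(benzyloxy)phenyl]-4-(2-ethoxyethoxy)chroman-3-ol; 13 (2R,3R)-5,7-bis(benzyloxy)-2-[3,5-bis(benzyloxy)-4-methoxyphenyl]chroman-3-ol
Product: 15 hepta-O-benzyl epiafzelechin-(4β→8)-4′-O-methylepigallocatechin (upper unit 2R,3R,4R; lower unit 2R,3R)
Conditions: 13 (3 equiv), TMSOTf (0.2 equiv), CH2Cl2, −78 °C; excess 13 recovered
Reagents that add atoms: none
Why: Lewis-acid-promoted Friedel–Crafts-type flavan coupling, in which TMSOTf ionises the 4-alkoxy group and C8 of 13 (the most nucleophilic position of the benzylated ring A) attacks the C4 cation anti to the 3-OH, setting the new C4 centre as 4β (R) with a 4→8 link, while the excess of 13 suppresses chain growth.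

Step 10
Reactants: 14 (2R,3R,4S)-5,7-bis(benzyloxy)-2-[4-(benzyloxy)phenyl]-4-(2-ethoxyethoxy)chroman-3-ol; 15 hepta-O-benzyl epiafzelechin-(4β→8)-4′-O-methylepigallocatechin
Product: 16 deca-O-benzyl epiafzelechin-(4β→8)-epiafzelechin-(4β→8)-4′-O-methylepigallocatechin (top unit 2R,3R,4R; middle unit 2R,3R,4S; bottom unit 2R,3R)
Conditions: 15 (2 equiv), TMSOTf (0.2 equiv), CH2Cl2, −78 → −40 °C; excess 15 recovered
Reagents that add atoms: none
Why: The same Lewis-acid-promoted Friedel–Crafts-type coupling, the only free C8 of 15 (upper unit) attacking the C4 cation anti to the 3-OH to set the top C4 as 4β (R), while the older C4 centre is untouched and is now designated S only because its CIP priorities change.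

Step 11
Reactants: 16 deca-O-benzyl epiafzelechin-(4β→8)-epiafzelechin-(4β→8)-4′-O-methylepigallocatechin
Product: 17 epiafzelechin-(4β→8)-epiafzelechin-(4β→8)-4′-O-methylepigallocatechin (CNP0146516.1)
Conditions: H2 (1 atm), Pd(OH)2/C, THF/MeOH/H2O (20:1:1), rt; Sephadex LH-20
Reagents that add atoms: none
Why: Catalytic hydrogenolysis cleaves the ten benzyl ethers and leaves the methyl ether, the three secondary alcohols and both interflavan bonds intact, so no stereocentre is formed or changed.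

**Compound list**
1 | 4-(benzyloxy)benzaldehyde | O=Cc1ccc(OCc2ccccc2)cc1 | starting material
2 | vinylzinc (R)-1-[4-(benzyloxy)phenyl]prop-2-en-1-olate | C=C[Zn]O[C@@H](c1ccc(OCc2ccccc2)cc1)C=C | intermediate (not isolated)
3 | (S)-[4-(benzyloxy)phenyl][(R)-oxiran-2-yl]methanol | O[C@@H](c1ccc(OCc2ccccc2)cc1)[C@H]1CO1 | intermediate
4 | 3,5-bis(benzyloxy)phenol | Oc1cc(OCc2ccccc2)cc(OCc2ccccc2)c1 | starting material
5 | (R)-2-{(R)-[3,5-bis(benzyloxy)phenoxy][4-(benzyloxy)phenyl]methyl}oxirane | c1ccccc1COc1cc(OCc2ccccc2)cc(O[C@H](c2ccc(OCc3ccccc3)cc2)[C@H]2CO2)c1 | intermediate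
6 | (2R,3R)-5,7-bis(benzyloxy)-2-[4-(benzyloxy)phenyl]chroman-3-ol | O[C@@H]1Cc2c(OCc3ccccc3)cc(OCc3ccccc3)cc2O[C@@H]1c1ccc(OCc2ccccc2)cc1 | intermediate
7 | 3,4,5-trihydroxybenzaldehyde | O=Cc1cc(O)c(O)c(O)c1 | starting material
8 | 3,5-dihydroxy-4-methoxybenzaldehyde | O=Cc1cc(O)c(OC)c(O)c1 | intermediate (not isolated)
9 | 3,5-bis(benzyloxy)-4-methoxybenzaldehyde | O=Cc1cc(OCc2ccccc2)c(OC)c(OCc2ccccc2)c1 | intermediate
10 | vinylzinc (R)-1-[3,5-bis(benzyloxy)-4-methoxyphenyl]prop-2-en-1-olate | C=C[Zn]O[C@@H](c1cc(OCc2ccccc2)c(OC)c(OCc2ccccc2)c1)C=C | intermediate (not isolated)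
11 | (S)-[3,5-bis(benzyloxy)-4-methoxyphenyl][(R)-oxiran-2-yl]methanol | O[C@@H](c1cc(OCc2ccccc2)c(OC)c(OCc2ccccc2)c1)[C@H]1CO1 | intermediate
12 | (R)-2-{(R)-[3,5-bis(benzyloxy)-4-methoxyphenyl][3,5-bis(benzyloxy)phenoxy]methyl}oxirane | c1ccccc1COc1cc(OCc2ccccc2)cc(O[C@H](c2cc(OCc3ccccc3)c(OC)c(OCc3ccccc3)c2)[C@H]2CO2)c1 | intermediate
13 | (2R,3R)-5,7-bis(benzyloxy)-2-[3,5-bis(benzyloxy)-4-methoxyphenyl]chroman-3-ol | O[C@@H]1Cc2c(OCc3ccccc3)cc(OCc3ccccc3)cc2O[C@@H]1c1cc(OCc2ccccc2)c(OC)c(OCc2ccccc2)c1 | intermediate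
14 | (2R,3R,4S)-5,7-bis(benzyloxy)-2-[4-(benzyloxy)phenyl]-4-(2-ethoxyethoxy)chroman-3-ol | CCOCCO[C@H]1c2c(OCc3ccccc3)cc(OCc3ccccc3)cc2O[C@H](c2ccc(OCc3ccccc3)cc2)[C@@H]1O | intermediate
15 | hepta-O-benzyl epiafzelechin-(4β→8)-4′-O-methylepigallocatechin; upper unit 2R,3R,4R, lower unit 2R,3R | COc1c(OCc7ccccc7)cc([C@H]2Oc3c(c(OCc7ccccc7)cc(OCc7ccccc7)c3[C@H]3c4c(OCc7ccccc7)cc(OCc7ccccc7)cc4O[C@H](c4ccc(OCc7ccccc7)cc4)[C@@H]3O)C[C@H]2O)cc1OCc1ccccc1 | intermediate
16 | deca-O-benzyl epiafzelechin-(4β→8)-epiafzelechin-(4β→8)-4′-O-methylepigallocatechin; top unit 2R,3R,4R, middle unit 2R,3R,4S, bottom unit 2R,3R | COc1c(OCc7ccccc7)cc([C@H]2Oc3c(c(OCc7ccccc7)cc(OCc7ccccc7)c3[C@H]3c4c(OCc7ccccc7)cc(OCc7ccccc7)c([C@H]5c6c(OCc7ccccc7)cc(OCc7ccccc7)cc6O[C@H](c6ccc(OCc7ccccc7)cc6)[C@@H]5O)c4O[C@H](c4ccc(OCc7ccccc7)cc4)[C@@H]3O)C[C@H]2O)cc1OCc1ccccc1 | intermediate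
17 | epiafzelechin-(4β→8)-epiafzelechin-(4β→8)-4′-O-methylepigallocatechin (CNP0146516.1) | COc1c(O)cc([C@H]2Oc3c(c(O)cc(O)c3[C@H]3c4c(O)cc(O)c([C@H]5c6c(O)cc(O)cc6O[C@H](c6ccc(O)cc6)[C@@H]5O)c4O[C@H](c4ccc(O)cc4)[C@@H]3O)C[C@H]2O)cc1O | target

**Step count**
Total: 11 steps. Longest linear sequence: 7 steps (4 → 5 → 6 → 7 → 9 → 10 → 11; the branch 1 → 2 → 3 → 8 → 9 → 10 → 11 is equally long).

**The three steps most likely to fail**

Step 1 (the proposed new tandem, used again in step 5). Zinc salts may disturb the titanium–tartrate catalyst, or the vinyl transfer may be less face-selective than alkyl transfer. The fallback is known chemistry and sets out from 1. CH2=CHMgBr in THF at 0 °C gives racemic 1-[4-(benzyloxy)phenyl]prop-2-en-1-ol F1. A Sharpless kinetic resolution (Ti(OiPr)4, L-(+)-DIPT, TBHP 0.6 equiv, 4 Å MS, CH2Cl2, −20 °C) then epoxidises only its (R)-enantiomer to the erythro epoxy alcohol, which is compound 3, where the fallback rejoins the route (at most half of the material). In the same way 9 gives racemic 1-[3,5-bis(benzyloxy)-4-methoxyphenyl]prop-2-en-1-ol F2 and rejoins at 11. This costs one extra step per series.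

Step 2 (Mitsunobu etherification). The carbinol is para-alkoxybenzylic, so partial ionisation would erode the C2 configuration, and the electron-rich phenol could also react at carbon. The fallback sets out from 1 and makes the aryl ether bond by catalytic allylic substitution instead. Horner–Wadsworth–Emmons olefination (triethyl phosphonoacetate, NaH, THF) gives ethyl (E)-3-[4-(benzyloxy)phenyl]prop-2-enoate F3. Reduction with i-Bu2AlH gives (E)-3-[4-(benzyloxy)phenyl]prop-2-en-1-ol F4, and ClCO2Me/pyridine gives (E)-3-[4-(benzyloxy)phenyl]prop-2-en-1-yl methyl carbonate F5. Iridium-catalysed asymmetric allylic etherification with the lithium salt of 4 ([Ir(cod)Cl]2, binaphthol-derived bis(1-phenylethyl)phosphoramidite, THF) gives the branched ether (S)-1,3-bis(benzyloxy)-5-({1-[4-(benzyloxy)phenyl]prop-2-en-1-yl}oxy)benzene F6. Epoxidation with mCPBA/NaHCO3 is not face-selective here, so the required epoxide is isolated by chromatography, and the fallback rejoins the route at 5.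

Step 10 (second coupling). Electrophile 14 has its own free C8 and can add to itself, and dimer 15 offers more than one nucleophilic position, so the trimer may come mixed with higher oligomers. The fallback sets out from 6 and caps C8. NBS in CH2Cl2 at −78 °C gives (2R,3R)-5,7-bis(benzyloxy)-2-[4-(benzyloxy)phenyl]-8-bromochroman-3-ol F7. DDQ/2-ethoxyethanol gives (2R,3R,4S)-5,7-bis(benzyloxy)-2-[4-(benzyloxy)phenyl]-8-bromo-4-(2-ethoxyethoxy)chroman-3-ol F8, which cannot self-condense. Coupling of F8 with 15 in a 1:1 ratio (TMSOTf, CH2Cl2, −78 °C) gives the C8-bromo deca-O-benzyl trimer F9. Hydrogenolysis (H2, Pd(OH)2/C, NaOAc, THF/MeOH/H2O) removes the bromine together with the benzyl groups, and the fallback rejoins the route at 17.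

**Further compounds**
F1 | step 1 | racemic 1-[4-(benzyloxy)phenyl]prop-2-en-1-ol | C=CC(O)c1ccc(OCc2ccccc2)cc1
F2 | step 1 | racemic 1-[3,5-bis(benzyloxy)-4-methoxyphenyl]prop-2-en-1-ol | C=CC(O)c1cc(OCc2ccccc2)c(OC)c(OCc2ccccc2)c1
F3 | step 2 | ethyl (E)-3-[4-(benzyloxy)phenyl]prop-2-enoate | CCOC(=O)/C=C/c1ccc(OCc2ccccc2)cc1
F4 | step 2 | (E)-3-[4-(benzyloxy)phenyl]prop-2-en-1-ol | OC/C=C/c1ccc(OCc2ccccc2)cc1
F5 | step 2 | (E)-3-[4-(benzyloxy)phenyl]prop-2-en-1-yl methyl carbonate | COC(=O)OC/C=C/c1ccc(OCc2ccccc2)cc1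
F6 | step 2 | (S)-1,3-bis(benzyloxy)-5-({1-[4-(benzyloxy)phenyl]prop-2-en-1-yl}oxy)benzene | c1ccccc1COc1cc(OCc2ccccc2)cc(O[C@H](c2ccc(OCc3ccccc3)cc2)C=C)c1
F7 | step 10 | (2R,3R)-5,7-bis(benzyloxy)-2-[4-(benzyloxy)phenyl]-8-bromochroman-3-ol | O[C@@H]1Cc2c(OCc3ccccc3)cc(OCc3ccccc3)c(Br)c2O[C@@H]1c1ccc(OCc2ccccc2)cc1
F8 | step 10 | (2R,3R,4S)-5,7-bis(benzyloxy)-2-[4-(benzyloxy)phenyl]-8-bromo-4-(2-ethoxyethoxy)chroman-3-ol | CCOCCO[C@H]1c2c(OCc3ccccc3)cc(OCc3ccccc3)c(Br)c2O[C@H](c2ccc(OCc3ccccc3)cc2)[C@@H]1O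
F9 | step 10 | C8-bromo deca-O-benzyl trimer (16 with bromine at C8 of the top unit) | COc1c(OCc7ccccc7)cc([C@H]2Oc3c(c(OCc7ccccc7)cc(OCc7ccccc7)c3[C@H]3c4c(OCc7ccccc7)cc(OCc7ccccc7)c([C@H]5c6c(OCc7ccccc7)cc(OCc7ccccc7)c(Br)c6O[C@H](c6ccc(OCc7ccccc7)cc6)[C@@H]5O)c4O[C@H](c4ccc(OCc7ccccc7)cc4)[C@@H]3O)C[C@H]2O)cc1OCc1ccccc1
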